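I started from the constants of this two-phase flask, which stand here with its charge and the questions asked.

    spent carrier + salt in the second phase ⇌ fresh carrier + spent salt in the second phase (K1 = 0.238, k1 = 10.0 M⁻¹ min⁻¹)
    substrate + fresh carrier → target + spent carrier (k2 = 83.1 M⁻¹ min⁻¹)
    fresh carrier + impurity → spent catalyst (k3 = 110 M⁻¹ min⁻¹)
    2 substrate → self-condensation product (k4 = 0.0305 M⁻¹ min⁻¹)

substrate 0.26 M; salt in the second phase 0.520 M; spent carrier 12 mM; impurity 5.4 mM; volume of the second phase over the first 1.0

- percent here means substrate units held: one self-condensation product counts as two
- where a step has two of a species, its rate is k times that concentration squared, and two are used at each turn
- in the second phase: salt in the second phase, spent salt in the second phase; everything else is in the first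
- charges count per volume of the first phase; a concentration in a rate is the amount of a species over the volume of its own phase; every rate counts per litre of the first phase
- charge of substrate (flask): 0.26 M

- the form that holds most of the catalyst when 50% of the substrate are converted (spent catalyst / spent carrier / fresh carrier)
- its share of the catalyst then
- apparent order in salt in the second phase when 50% of the substrate are converted (percent change of the rate of making target for one percent more salt in the second phase charged)
- factor on the rate of making target when 50% of the substrate are converted if salt in the second phase is charged twice over

Per carrier at the charged amounts, fresh carrier was lost to impurity at 36 h⁻¹, far more slowly than it reacted with substrate at 1300 h⁻¹, so I treated the live carrier as balanced from moment to moment. Setting self-condensation aside, at 50% conversion I took substrate as 0.130 M, spent salt as 0.130 M and salt as 0.390 M. That gave 0.240 for the carrier ratio: fresh carrier over spent carrier, the forward exchange per spent carrier divided by the reverse exchange plus the substrate step per fresh carrier. Impurity and substrate competed for fresh carrier with a selectivity factor of 1.32, which put 27.0% of the catalyst into spent catalyst. The rest, divided by one plus the ratio, left spent carrier with 58.9%. My reckoning went no further, to neither order nor factor.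

The forecast named spent carrier at 59.5%, with order 1.03 and factor 1.81, holding that “regeneration is slow against the substrate step and the reverse exchange with spent salt”.

The simulation gave spent carrier at 59.7%, the resting state of the round, beside 14.4% fresh carrier and 25.9% spent catalyst, with order 1.0 and factor 1.81.

The carrier ratio in the flask then read 0.242, beside my 0.240. The rate at which fresh carrier was made over the rate at which it was used up, each step taken net, stood at 0.996 at 0.0681 h. At 10.0 h substrate stood at 0%, which removes the substrate term and leaves the equilibrium constant times salt over spent salt. Salt held 51% of its charge and spent salt the remainder, so the ratio came to 0.249, and the flask held 11.0% fresh carrier against 44.0% spent carrier, a ratio of 0.250.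

(The numbers are assumed; the flask was simulated.)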